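**Plan**
- Retrosynthesis: the three phenols are masked as acetates. The three aryl–CH2 bonds (C6–CH2 and C8–CH2 on ring A, C5'–CH2 on ring B) are then cut together, giving one triiodide and a prenylstannane. The three carbon–iodine bonds lead back to (2S)-hesperetin.
- Enabling feature: the target is hesperetin with prenyl groups at C6, C8 and C5'. C6 and C8 are the only free carbons of the phloroglucinol ring A. C5' is the free carbon ortho to the 4'-methoxy group of ring B. Each site can therefore be iodinated selectively and all three aryl iodides coupled in one flask.
- Forward: no ring is built, because rings A, B and C and all six oxygens come with hesperetin. The order is ring A diiodination, acetylation, ring B iodination, threefold prenyl coupling, deacetylation.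
- Stereochemistry: the only stereocentre, C2 (S), is bought with hesperetin and carried through steps that are non-basic or near neutral.

Key step: step 5

**Remarks**
- Assumption: (2S)-hesperetin, the aglycone of citrus hesperidin, is purchased as the single enantiomer and its optical purity is confirmed before use.
- Assumption: where one transformation occurs two or three times in one flask (steps 1, 2, 5, 6), the partly converted species arise as mixtures of positional isomers and are not treated as discrete intermediates.

**Route**

Step 1
Reactants: 1 (2S)-hesperetin
Product: 2 (2S)-6,8-diiodohesperetin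
Conditions: N-iodosuccinimide (2.05 equiv), DMF, 0 °C to rt, dark
Reagents that add atoms: N-iodosuccinimide, O=C1CCC(=O)N1I
Why: Electrophilic aromatic iodination: ring A, a phloroglucinol ring that reacts through its acidic 7-OH, is far more nucleophilic than the guaiacol-type ring B and has only C6 and C8 free, so two equivalents of N-iodosuccinimide without acid should stop at the 6,8-diiodide while C2 is untouched.

Step 2
Reactants: 2 (2S)-6,8-diiodohesperetin
Product: 3 (2S)-6,8-diiodohesperetin 5,7,3'-triacetate
Conditions: Ac2O (4 equiv), pyridine, DMAP (cat.), CH2Cl2, 0 °C to rt
Reagents that add atoms: acetic anhydride, CC(=O)OC(C)=O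
Why: Nucleophile-catalysed O-acylation (DMAP, Ac2O) of all three phenols, the chelated and iodine-flanked ones included, under amine-base conditions too mild and brief to open ring C by retro-oxa-Michael reaction, so C2 stays (S).

Step 3
Reactants: 3 (2S)-6,8-diiodohesperetin 5,7,3'-triacetate
Product: 4 (2S)-6,8,5'-triiodohesperetin 5,7,3'-triacetate
Conditions: I2 (1.2 equiv), CF3CO2Ag (1.2 equiv), CH2Cl2, 0 °C to rt, dark
Reagents that add atoms: iodine, [I][I]
Why: Electrophilic aromatic iodination by trifluoroacetyl hypoiodite formed from I2 and CF3CO2Ag: ring A is fully substituted, the ester-masked 3'-oxygen is only a weak director, and the 4'-methoxy group, whose para carbon C1' is occupied, sends iodine to its free ortho carbon C5', which is also the less hindered of the open sites C5' and C6'.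

Step 4
Reactants: 5 prenyl bromide (1-bromo-3-methylbut-2-ene); 6 tributyltin chloride
Product: 8 tributyl(3-methylbut-2-enyl)stannane, via 3-methylbut-2-enylmagnesium bromide 7 (not isolated)
Conditions: Mg turnings (1.3 equiv), THF, 5 added dropwise to Mg and 6 at 0 °C, then rt; vacuum distillation
Reagents that add atoms: none
Why: Barbier-type reaction: the allylic Grignard reagent formed on the magnesium surface is trapped at once by the tin chloride, which limits Wurtz dimerisation, and tin ends up on the unsubstituted CH2 terminus because the primary prenylstannane is the sterically and thermodynamically preferred isomer.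

Step 5
Reactants: 4 (2S)-6,8,5'-triiodohesperetin 5,7,3'-triacetate; 8 tributyl(3-methylbut-2-enyl)stannane (4.5 equiv)
Product: 9 (2S)-6,8,5'-triprenylhesperetin 5,7,3'-triacetate
Conditions: Pd2(dba)3 (10 mol%), P(2-furyl)3 (40 mol%), degassed DMF, 70 °C
Reagents that add atoms: none
Why: Each aryl iodide adds oxidatively to zerovalent palladium, the prenylstannane transmetalates to the resulting arylpalladium iodide (divalent palladium) to give an aryl(allyl)palladium species that interconverts between sigma- and pi-allyl forms, and reductive elimination forms the aryl–CH2 bond; with excess 8 this cycle should run three times, at C6, C8 and C5'. The closest known reaction type is the Stille allylation of aryl halides with allyl- and prenyltributylstannanes. No ring is closed and no stereocentre is created; C2 is remote from the reacting carbons and the medium is neutral and free of base or fluoride, so ring C stays closed and the aryl acetates, which do not add to zerovalent palladium, stay in place. The selectivity required is linear versus reverse prenyl transfer: in the crowded aryl(allyl)palladium intermediates, each flanked by one or two ortho oxygen substituents, reductive elimination should occur at the unsubstituted CH2 terminus of the allyl ligand and not at its CMe2 terminus. The weakly donating P(2-furyl)3 speeds transmetalation, so protodeiodination at the hindered C6 and C8 positions should not compete.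

Step 6
Reactants: 9 (2S)-6,8,5'-triprenylhesperetin 5,7,3'-triacetate
Product: 10 isoamoritin
Conditions: NH4OAc (10 equiv), MeOH–H2O (4:1), rt
Reagents that add atoms: none
Why: Ammonium acetate-mediated transesterification of aryl acetates to methanol at near-neutral pH, which cleaves the activated phenolic esters while being too weakly basic to open ring C to the chalcone (C2 stays S) and too weakly acidic to add the freed phenols across the prenyl double bonds.

**Compound list**
1 | (2S)-hesperetin, (2S)-5,7-dihydroxy-2-(3-hydroxy-4-methoxyphenyl)chroman-4-one | COc1ccc([C@@H]2CC(=O)c3c(O)cc(O)cc3O2)cc1O | starting material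
2 | (2S)-6,8-diiodohesperetin, (2S)-5,7-dihydroxy-2-(3-hydroxy-4-methoxyphenyl)-6,8-diiodochroman-4-one | COc1ccc([C@@H]2CC(=O)c3c(O)c(I)c(O)c(I)c3O2)cc1O | intermediate
3 | (2S)-6,8-diiodohesperetin 5,7,3'-triacetate, (2S)-2-(3-acetoxy-4-methoxyphenyl)-6,8-diiodo-4-oxochroman-5,7-diyl diacetate | COc1ccc([C@@H]2CC(=O)c3c(OC(C)=O)c(I)c(OC(C)=O)c(I)c3O2)cc1OC(C)=O | intermediate
4 | (2S)-6,8,5'-triiodohesperetin 5,7,3'-triacetate, (2S)-2-(3-acetoxy-5-iodo-4-methoxyphenyl)-6,8-diiodo-4-oxochroman-5,7-diyl diacetate | COc1c(OC(C)=O)cc([C@@H]2CC(=O)c3c(OC(C)=O)c(I)c(OC(C)=O)c(I)c3O2)cc1I | intermediate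
5 | prenyl bromide, 1-bromo-3-methylbut-2-ene | CC(C)=CCBr | starting material
6 | tributyltin chloride | CCCC[Sn](Cl)(CCCC)CCCC | starting material
7 | 3-methylbut-2-enylmagnesium bromide | CC(C)=CC[Mg]Br | intermediate
8 | tributyl(3-methylbut-2-enyl)stannane | CC(C)=CC[Sn](CCCC)(CCCC)CCCC | intermediate
9 | (2S)-6,8,5'-triprenylhesperetin 5,7,3'-triacetate, (2S)-2-[3-acetoxy-4-methoxy-5-(3-methylbut-2-enyl)phenyl]-6,8-bis(3-methylbut-2-enyl)-4-oxochroman-5,7-diyl diacetate | COc1c(OC(C)=O)cc([C@@H]2CC(=O)c3c(OC(C)=O)c(CC=C(C)C)c(OC(C)=O)c(CC=C(C)C)c3O2)cc1CC=C(C)C | intermediate
10 | isoamoritin, (2S)-5,7-dihydroxy-2-[3-hydroxy-4-methoxy-5-(3-methylbut-2-enyl)phenyl]-6,8-bis(3-methylbut-2-enyl)chroman-4-one | COc1c(O)cc([C@@H]2CC(=O)c3c(O)c(CC=C(C)C)c(O)c(CC=C(C)C)c3O2)cc1CC=C(C)C | target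

**Count**
Total steps: 6. Longest linear sequence: 5 steps (steps 1, 2, 3, 5, 6 from compound 1); step 4 is a one-step branch to the stannane.

**Steps most likely to fail**

Step 5. The threefold prenyl transfer may stall after one or two couplings, lose iodine by protodeiodination at the hindered C6 and C8 positions, or bond through the substituted allyl terminus to give reverse-prenyl chains. The fallback installs the chains in two stages. Triiodide 4 would be coupled with allyltributylstannane under the same zerovalent palladium catalysis (Pd2(dba)3, P(2-furyl)3, DMF); the smaller, symmetrical allyl group transmetalates more readily and has no regiochemical ambiguity. This should give (2S)-6,8,5'-triallylhesperetin 5,7,3'-triacetate F1. Threefold olefin cross-metathesis of F1 with excess 2-methylbut-2-ene and the second-generation Grubbs catalyst in CH2Cl2 at 40 °C would then convert each allyl group into a prenyl group and rejoin the route at 9.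

Step 3. Electrophilic attack on ring B may be diverted to C6' (para to the acetate), or the deactivated ring may react sluggishly, giving mixtures of regioisomers. The fallback selects the position by sterics instead of electronics. From 3, iridium-catalysed C–H borylation ([Ir(OMe)(cod)]2, 4,4'-di-tert-butyl-2,2'-bipyridine, B2pin2, THF, 60 °C) should occur at C5', the only ring B CH whose single ortho neighbour is the small methoxy group. C2' is flanked on both sides and C6' lies next to the chromanone carbon. Ring A has no CH, and aryl iodides, esters and ketones are tolerated by this catalyst. The product would be (2S)-6,8-diiodo-5'-(pinacolboryl)hesperetin 5,7,3'-triacetate F2. Ipso-iododeboronation with NaI and chloramine-T in aqueous THF at rt would rejoin the route at 4.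

Step 6. The acetates flanked by prenyl groups may resist the mild solvolysis; forcing it with stronger base would open ring C to the chalcone and erode the C2 configuration, and acid would cyclise the prenyl phenols to chromans. The fallback inverts the order of the last two operations. From 4, the same NH4OAc treatment in aqueous methanol would give (2S)-6,8,5'-triiodohesperetin F3. This cleavage should be easier because iodine-flanked phenoxides are better leaving groups and no alkene is present. The threefold Stille prenylation with 8 (Pd2(dba)3, P(2-furyl)3, DMF) would then be run on the free triphenol, which the neutral tin coupling tolerates, rejoining the route directly at 10.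

**Further compounds**
F1 | step 5 | (2S)-6,8,5'-triallylhesperetin 5,7,3'-triacetate | COc1c(OC(C)=O)cc([C@@H]2CC(=O)c3c(OC(C)=O)c(CC=C)c(OC(C)=O)c(CC=C)c3O2)cc1CC=C
F2 | step 3 | (2S)-6,8-diiodo-5'-(pinacolboryl)hesperetin 5,7,3'-triacetate | COc1c(OC(C)=O)cc([C@@H]2CC(=O)c3c(OC(C)=O)c(I)c(OC(C)=O)c(I)c3O2)cc1B1OC(C)(C)C(C)(C)O1
F3 | step 6 | (2S)-6,8,5'-triiodohesperetin | COc1c(O)cc([C@@H]2CC(=O)c3c(O)c(I)c(O)c(I)c3O2)cc1I
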